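South takes more Z than any earlier run and stands longer, so I had to carry those runs forward in both.

| flask | D | Z | L | remark | time |
|---|---|---|---|---|---|
| theta | 20 mM | 0.43 equiv (fed, over 4.0 min) | 5 equiv | run made earlier; the fed solution adds 0.50 times the starting volume |  |
| delta | 20 mM | 1.1 equiv (fed, over 4.0 min) | 5 equiv | run made earlier; the fed solution adds 0.50 times the starting volume |  |
| epsilon | 20 mM | 1.6 equiv (fed, over 4.0 min) | 5 equiv | run made earlier; the fed solution adds 0.50 times the starting volume |  |
| south-east | 20 mM | 0.500 equiv (fed, over 4.0 min) | 5.00 equiv | the fed solution adds 0.50 times the starting volume | 3.0 h |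
| south | 20 mM | 2.00 equiv (fed, over 4.0 min) | 5.00 equiv | the fed solution adds 0.50 times the starting volume | 3.0 h |
| north-west | 20 mM | 0.800 equiv (fed, over 4.0 min) | 5.00 equiv | the fed solution adds 0.50 times the starting volume | 3.0 h |

| run | time / min | Q / % | E / % |
|---|---|---|---|
| theta | 20.0 | 0 | 0.3 |
| theta | 40.0 | 0.2 | 0.5 |
| theta | 50.0 | 0.2 | 0.6 |
| theta | 80.0 | 0 | 1.1 |
| theta | 90.0 | 0.9 | 1.5 |
| delta | 20.0 | 0 | 1.2 |
| delta | 40.0 | 0.6 | 1.7 |
| delta | 50.0 | 0.8 | 2.8 |
| delta | 80.0 | 1.7 | 5.0 |
| delta | 90.0 | 2.0 | 5.5 |
| epsilon | 8.00 | 0 | 0.1 |
| epsilon | 15.0 | 0 | 0.9 |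
| epsilon | 25.0 | 0.3 | 1.6 |
| epsilon | 50.0 | 1.4 | 5.1 |
| epsilon | 90.0 | 4.8 | 7.4 |

(standard deviation of a reading: 0.3 percentage points)

- every charge counts on the volume at the start, and the solution that is fed holds the whole dose
- the earlier runs were read with a standard deviation of 0.3 percentage points
- a reading or a percentage of E counts all its forms, free or not

1. which of these holds the largest part of the D at the end of south-east (X / E / D / Q)
2. which of these holds the largest part of the D at the end of south (X / E / D / Q)
3. which of these holds the largest part of the D at the end of north-west (X / E / D / Q)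
4. final Q in south, as a percentage of the D charged

1. The puzzle: going from delta to epsilon, Z rose by a factor 1.45. At 90.0 min, the E reading rose by a factor 1.35, but the Q reading rose by 2.40.

2. I took Q to be made from E, so I divided final cQ by the area under cE. This gives a drain constant for E, a pseudo-first-order constant: 0.0137 /min in epsilon and 0.00858 /min in delta, as readings.

3. Their ratio, 1.60, sits near the Z factor. So Q's factor is two factors multiplied: this one and 1.50 in the area under cE.

4. Scaled from epsilon by the Z charge, my estimate of south's drain constant is 0.0171 /min.

5. I took cE + cQ as proportional to Z and time, which gives 30.5% for south at 3.0 h.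

6. First round, for south: supply equals drain at cE = 9.89%, leaving cQ = 20.6%.

7. Second round, for south: putting the approach to that level back in, I got cQ = 21.1%.

The forecast named D, X and X as largest in south-east, south and north-west, with 16% for Q in south: “leaving Q around 16%”. My Q stood above that.

South ended with Q at 21.2%. Of the four asked about, D, X, E and Q, the largest at the end was D in south-east at 22.8%, Q in south at 21.2%, and D in north-west at 20.7%.

    D + Z → L + X (k = 0.00978 /M/s)
    X + Z → L + E (k = 0.0168 /M/s)
    E + Z → L + Q (k = 0.0151 /M/s)
    D + E ⇌ J, settled at all times (K = 62.6 /M)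
    D ⇌ G (K = 2.71, k = 0.00298 /s)

At the end of south, 51% of its Z was left. In south, from 1.50 h to 3.00 h, 0.0171 /min on the flask's cE, J counted in, gives 17 percentage points of Q, and the flask gained 13 points.

With 5.00 equiv of Z in place of south's charge, the drain constant scales to 0.0428 /min, and the same reckoning gives cQ = 66.4%. The computed flask gives 63.3%.

The readings are simulated with constants of no real substance; the scatter is artificial.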